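The readings were computed for an exercise; the scatter is artificial.

The reading falls at 2.0 h, the same time as the last reading of both earlier runs, so the stretch to cover lies in the charge of J, not in time.

| flask | J | Z | remark | time |
|---|---|---|---|---|
| larch | 18 mM | 11 mM (held) | run made earlier |  |
| oak | 40 mM | 11 mM (held) | run made earlier |  |
| flask | 27 mM | 11 mM (held) |  | 2.0 h |

| run | time / min | Q / % |
|---|---|---|
| larch | 10.0 | 20.5 |
| larch | 30.0 | 22.4 |
| larch | 60.0 | 17.8 |
| larch | 80.0 | 13.7 |
| larch | 120 | 9.4 |
| oak | 25.0 | 23.5 |
| oak | 50.0 | 19.6 |
| oak | 80.0 | 14.1 |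
| oak | 90.0 | 13.0 |
| oak | 120 | 9.4 |

(readings scatter by 0.5 percentage points)

- the earlier runs were read with a standard deviation of 0.5 percentage points
- at the start none of Z is in solution

* amount of Q at 2.0 h, in percent of the J charged
* the change that raises the amount of Q at 2.0 h, in percent of the J charged most ("none" if none brings more than 2 percentage points) (south-west / north-east / none)
* amount of Q at 2.0 h, in percent of the J charged, after south-west

- south-west: doubling the saturation concentration of Z, all else as stated
- north-east: doubling the transfer coefficient of Z, all else as stated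

**What do you take from larch?** Q falls from 17.8 % at 60.0 min to 9.4 % at 120 min, which reads as 65.1 min. That is the tail half-life, the time over which the falling percentage of Q drops by a factor of two.

**Why trust it at another charge?** Oak, with 40 mM of J against 18 mM, falls from 19.6 % at 50.0 min to 9.4 % at 120 min. That reads as 66.0 min, close to larch.

**So the flask?** Its 27 mM of J lies above larch and below oak, and both runs read 9.4 % at 120 min. I commit to 9.40 %.

**But you never varied the gas.** True: both runs stood at 11 mM. The readings give no sign for either change, so I name none.

The forecast gives 9.4 %, chooses south-west and expects 13.5 % after it, on the ground “If Z drives formation”.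

    J ⇌ G (K = 2.30, k = 0.0400 s⁻¹)
    D + Q → L (k = 0.0520 M⁻¹ s⁻¹)
    Z ⇌ D, rate k3*(csat - [D]) (kL = 0.170 s⁻¹)
    J + D ⇌ Q (K = 180 M⁻¹, k = 0.190 M⁻¹ s⁻¹)

Here D is dissolved Z, L the other product and G a species formed on the way. The flask gives 9.51 % of Q; the choice is none: south-west lowers Q by 7.9 percentage points to 1.59 %, and north-east lowers it by 0.033 points. This flask is not at rest at 2.0 h: J stands at 6.63 %, G at 15.4 %, L at 68.5 %. With cD at 11.0 mM, the step from D and Q to L is pseudo-first-order; its half-life of 20.3 min at 0.380 h is shorter than the tail half-life. Counting 5.53 tail half-lives of 65.1 min from 9.51 % gives an estimate of 0.206 %; the same flask read at 8.0 h holds 0.229 %. At 20.0 h it holds 0 % of Q and >99.9 % of L.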